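**Retrosynthetic overview**

1. Ring numbering used here: O1, C2 (methyl), C3 (CH2OH), C4 (acetate arm), C5 (CO2Me), C6 (=CH–O). The primary alcohol is traced back to the C3 aldehyde (hydride) and the side-chain ester to the free acid plus hydroxytyrosol (Mitsunobu); the catechol ring is bought.
2. Key disconnection: the enol ether bond O1–C6 and the bond C3–C4 are cut together. This divides the ring into O1–C2–C3, which is (R)-3-hydroxybutanal with its hydroxyl oxygen and α-carbon as a 1,3-O,C-dinucleophile, and C6=C5(CO2Me)–C4–CH2–CO2H, which is methyl coumalate.
3. Enabling feature: the string O–C6H=C5(CO2Me)–C4–CH2–C(=O)O of the target is, atom for atom, the perimeter of the 2-pyranone ring of methyl coumalate (its own numbering O1, C2(=O), C3, C4, C5(CO2Me), C6). The C6–O1 enol-lactone bond is a vinylogous anhydride, so C6 carries a leaving group for the incoming oxygen, and the C3=C4 enoate is the Michael acceptor for the α-carbon. The lactone is thus a temporary ring, opened in the key step to leave the acetic acid arm.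
4. Stereochemistry: C2 comes from the chiral pool ((R)-butane-1,3-diol); C3 and C4 are set in the key step by a chiral secondary amine matched with C2, and C3 stays epimerisable until the last step.
5. Ring order: the bought pyranone ring is opened and the dihydropyran is closed in the same flask; no other ring is formed.

Key step: step 2

Remark: the target is the all-trans (2R,3R,4S) dihydropyran (methyl and acetate arm cis to each other, hydroxymethyl trans to both). C3 is α to an aldehyde until the last step and is assumed to equilibrate to this arrangement.

**Step 1**
Reactants: 1 (R)-butane-1,3-diol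
Product: 2 (R)-3-hydroxybutanal
Conditions: 2,2,6,6-tetramethylpiperidin-1-oxyl (TEMPO, 10 mol%), PhI(OAc)2 (1.1 equiv), CH2Cl2, 0 °C to rt; short silica plug, used at once
Reagents that add atoms: none
Why: Oxoammonium oxidation with TEMPO and PhI(OAc)2 is a known way to take the primary hydroxyl of a 1,3-diol to the aldehyde in the presence of the secondary one, and it leaves the carbinol stereocentre untouched.

**Step 2**
Reactants: 2 (R)-3-hydroxybutanal; 3 methyl coumalate (methyl 2-oxo-2H-pyran-5-carboxylate)
Product: 6 2-[(2R,3S,4S)-3-formyl-5-(methoxycarbonyl)-2-methyl-3,4-dihydro-2H-pyran-4-yl]acetic acid, via DABCO vinylammonium betaine 4 (not isolated), via vinyl ether acid 5 (not isolated)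
Conditions: 3, 1,4-diazabicyclo[2.2.2]octane (DABCO, 1.1 equiv), MeCN, 0 °C; add 2, rt; then CF3CO2H (1.1 equiv), (S)-2-[diphenyl(trimethylsilyloxy)methyl]pyrrolidine (20 mol%), 30 °C (one flask)
Reagents that add atoms: none
Why: Proposed new method: DABCO adds to C6 of the 2-pyranone 3 and the adduct expels the lactone carboxylate (the ring is a vinylogous anhydride) to give betaine 4, the secondary hydroxyl of 2 then replaces DABCO at that carbon by addition–elimination (the delocalised glutaconate-type adduct lets the enoate relax from Z to E) to give vinyl ether acid 5, and, once the tertiary amine is neutralised, the pyrrolidine catalyst converts the aldehyde into an enamine whose α-carbon adds to the β-carbon of the enoic acid. The closest known reaction types are the amine-induced opening of coumalates at C6, the tertiary-amine-mediated O-vinylation of alcohols with β-activated acrylates, and the amine-catalysed oxa-Michael/Michael route to 3-formylchromans, of which the second stage is the aliphatic counterpart; the transfer of a 2-pyranone onto a hydroxy aldehyde in this way is not known. The only ring formed, the dihydropyran, closes by 6-exo-trig Michael addition that makes C3–C4, its O1–C6 bond having been made in the first stage, while the pyranone ring is lost. C2 comes unchanged from 2; C3 is set on the enamine face left open by the diphenyl(silyloxy)methyl group of the (S)-catalyst and, being α to the aldehyde, can relax to the trans arrangement; C4 is set in a half-chair transition state with the C2 methyl pseudo-equatorial and the enamine and enoate anti, which should put the acetic acid arm trans to the formyl group and cis to the methyl group. The step needs oxygen before carbon attack on the pyranone and attack at C6 in place of the lactone carbonyl: the first is secured because 3 is consumed as betaine 4 before 2 is added and no enamine of 2 exists until the secondary amine is added, the second because acyl attack is reversible whereas attack at C6 ends in irreversible loss of the carboxylate. A retro-oxa-Michael opening of the enamine, if it occurs, should be returned to the (R)-configuration at C2 by the same (S)-catalyst through its iminium ion.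

**Step 3**
Reactants: 6 2-[(2R,3S,4S)-3-formyl-5-(methoxycarbonyl)-2-methyl-3,4-dihydro-2H-pyran-4-yl]acetic acid; 7 hydroxytyrosol (4-(2-hydroxyethyl)benzene-1,2-diol)
Product: 8 methyl (2R,3S,4S)-4-{2-[2-(3,4-dihydroxyphenyl)ethoxy]-2-oxoethyl}-3-formyl-2-methyl-3,4-dihydro-2H-pyran-5-carboxylate
Conditions: PPh3, diisopropyl azodicarboxylate (DIAD), THF, 0 °C to rt
Reagents that add atoms: none
Why: Mitsunobu esterification, in which the betaine is protonated only by the carboxylic acid (far more acidic than the two phenols) and only the primary hydroxyl of 7 is activated, so the carboxylate should be alkylated without catechol protection and without touching a stereocentre.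

**Step 4**
Reactants: 8 methyl (2R,3S,4S)-4-{2-[2-(3,4-dihydroxyphenyl)ethoxy]-2-oxoethyl}-3-formyl-2-methyl-3,4-dihydro-2H-pyran-5-carboxylate
Product: 9 methyl (2R,3R,4S)-4-{2-[2-(3,4-dihydroxyphenyl)ethoxy]-2-oxoethyl}-3-(hydroxymethyl)-2-methyl-3,4-dihydro-2H-pyran-5-carboxylate (target)
Conditions: NaBH4, MeOH/THF, −40 °C; AcOH quench at −40 °C
Reagents that add atoms: none
Why: Borohydride reduction of an aldehyde is much faster than that of the saturated ester or the vinylogous carbonate at −40 °C, the cold acidic quench should keep the new primary alkoxide from closing onto the side-chain ester, and the geometry at C3 is carried over from 8 (the descriptor changes from S to R only because the substituent priorities change).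

**Compound list**

1 | (R)-butane-1,3-diol | C[C@@H](O)CCO | starting material
2 | (R)-3-hydroxybutanal | C[C@@H](O)CC=O | intermediate
3 | methyl coumalate (methyl 2-oxo-2H-pyran-5-carboxylate) | COC(=O)C1=COC(=O)C=C1 | starting material
4 | (2Z,4E)-4-[(4-aza-1-azoniabicyclo[2.2.2]octan-1-yl)methylidene]-5-methoxy-5-oxopent-2-enoate (DABCO vinylammonium betaine) | [O-]C(=O)/C=C\C(=C/[N+]12CCN(CC1)CC2)C(=O)OC | intermediate (not isolated)
5 | (2E,4E)-5-methoxy-5-oxo-4-({[(2R)-4-oxobutan-2-yl]oxy}methylidene)pent-2-enoic acid (vinyl ether acid) | C[C@H](CC=O)O/C=C(\C=C\C(O)=O)C(=O)OC | intermediate (not isolated)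
6 | 2-[(2R,3S,4S)-3-formyl-5-(methoxycarbonyl)-2-methyl-3,4-dihydro-2H-pyran-4-yl]acetic acid | COC(=O)C1=CO[C@H](C)[C@@H](C=O)[C@@H]1CC(=O)O | intermediate
7 | hydroxytyrosol, 4-(2-hydroxyethyl)benzene-1,2-diol | OCCc1ccc(O)c(O)c1 | starting material
8 | methyl (2R,3S,4S)-4-{2-[2-(3,4-dihydroxyphenyl)ethoxy]-2-oxoethyl}-3-formyl-2-methyl-3,4-dihydro-2H-pyran-5-carboxylate | COC(=O)C1=CO[C@H](C)[C@@H](C=O)[C@@H]1CC(=O)OCCc1ccc(O)c(O)c1 | intermediate
9 | methyl (2R,3R,4S)-4-{2-[2-(3,4-dihydroxyphenyl)ethoxy]-2-oxoethyl}-3-(hydroxymethyl)-2-methyl-3,4-dihydro-2H-pyran-5-carboxylate | COC(=O)C1=CO[C@H](C)[C@@H](CO)[C@@H]1CC(=O)OCCc1ccc(O)c(O)c1 | target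

Total step count: 4. Longest linear sequence: 4 steps (1 → 2 → 6 → 8 → 9).

**Steps most likely to fail**

1. Step 2 (proposed new method).
   - What may go wrong in the first stage: the free hydroxy aldehyde may undergo aldol or Morita–Baylis–Hillman-type carbon–carbon bond formation in place of O-vinylation.
   - What may go wrong in the second stage: the enamine may lose the vinylogous carboxylate by β-elimination, the secondary amine may exchange with the vinyl ether, the Michael closure onto a free enoic acid may be too slow, or the facial selectivity at C4 may be poor.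

2. Step 4.
   - What may go wrong: the primary alkoxide (or borate) formed in the reduction may close onto the side-chain ester, giving a δ-lactone with loss of hydroxytyrosol; the basic medium may also open the β-alkoxy aldehyde by retro-oxa-Michael reaction before it is reduced.
   - Fallback: the reduction is moved in front of the esterification and the hydroxyl is carried as a silyl ether. It sets out from 6 and comes back at 9. Compound 6 is reduced as its sodium salt (NaBH4, MeOH, 0 °C) to hydroxy acid F1, which is kept as the carboxylate. Silylation (tert-butyldimethylsilyl chloride, imidazole, DMF) gives bis-silyl compound F2, whose silyl ester is cleaved (K2CO3, MeOH/H2O) to silyl ether acid F3. Mitsunobu esterification with 7 as in step 3 gives silyl ether ester F4. Removal of the silyl ether under non-basic conditions (HF·pyridine, THF/pyridine, 0 °C) should give 9 without an alkoxide ever facing the ester.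

3. Step 3.
   - What may go wrong: alkylation or acylation at the catechol oxygens, and epimerisation or ring opening of the β-alkoxy aldehyde by the basic betaine.
   - Fallback: the acyl partner is activated on an enzyme in place of activating the alcohol as an oxyphosphonium ion. It sets out from 6 and 7, comes back at 8 and makes no new compound (F0). Lipase-catalysed esterification (immobilised Candida antarctica lipase B, molecular sieves, tert-amyl alcohol, 40 °C) is a transformation known to acylate hydroxytyrosol only at its primary hydroxyl under neutral conditions.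

**Further compounds**

F1 | step 4 | 2-[(2R,3R,4S)-3-(hydroxymethyl)-5-(methoxycarbonyl)-2-methyl-3,4-dihydro-2H-pyran-4-yl]acetic acid | COC(=O)C1=CO[C@H](C)[C@@H](CO)[C@@H]1CC(=O)O
F2 | step 4 | tert-butyldimethylsilyl 2-[(2R,3R,4S)-3-{[(tert-butyldimethylsilyl)oxy]methyl}-5-(methoxycarbonyl)-2-methyl-3,4-dihydro-2H-pyran-4-yl]acetate | COC(=O)C1=CO[C@H](C)[C@@H](CO[Si](C)(C)C(C)(C)C)[C@@H]1CC(=O)O[Si](C)(C)C(C)(C)C
F3 | step 4 | 2-[(2R,3R,4S)-3-{[(tert-butyldimethylsilyl)oxy]methyl}-5-(methoxycarbonyl)-2-methyl-3,4-dihydro-2H-pyran-4-yl]acetic acid | COC(=O)C1=CO[C@H](C)[C@@H](CO[Si](C)(C)C(C)(C)C)[C@@H]1CC(=O)O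
F4 | step 4 | methyl (2R,3R,4S)-3-{[(tert-butyldimethylsilyl)oxy]methyl}-4-{2-[2-(3,4-dihydroxyphenyl)ethoxy]-2-oxoethyl}-2-methyl-3,4-dihydro-2H-pyran-5-carboxylate | COC(=O)C1=CO[C@H](C)[C@@H](CO[Si](C)(C)C(C)(C)C)[C@@H]1CC(=O)OCCc1ccc(O)c(O)c1
F0 | step 3 | none | none
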